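**Strategy.** The cyclohexenone ring (C-1 carbonyl, C-2 amide, C-3 vinylic CH, C-4 carbinol, C-5/C-6 epoxide) is opened between C-3 and C-4. Two features are exploited: the amide nitrogen on C-2 and the hydroxyl on C-4 are 1,3-related, so C-3 is an enamide β-carbon and C-4 a ketone carbon; and C-1 and C-4, both oxygenated and joined through the cis C-5/C-6 unit, are the α-carbons of a furan. In one operation singlet oxygen opens a flat 2,5-disubstituted furyl enamide to a (Z)-ene-1,4-dione, which closes by a phosphoric-acid-catalysed aza-ene aldol to the 2-amido-p-quinol, forming the ring and the C-4 stereocentre. Face-selective epoxidation and a Stille coupling complete the target.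

Key step: step 6

Assumption: the sense of induction of the chiral phosphoric acid in step 6 cannot be predicted with confidence; the catalyst enantiomer that leads to 14 would be assigned by a test reaction.

Step 1
Reactants: 1 (E)-4-methylpent-2-enal; 2 triethyl (E)-4-phosphonocrotonate
Product: 3 ethyl (2E,4E,6E)-8-methylnona-2,4,6-trienoate
Conditions: LiN(SiMe3)2, THF, −78 to 0 °C
Reagents that add atoms: none
Why: Horner–Wadsworth–Emmons olefination of the vinylogous phosphonate anion at its α-carbon should give the new C-4/C-5 double bond with E geometry, the other two E alkenes being carried in from 1 and 2.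

Step 2
Reactants: 3 ethyl (2E,4E,6E)-8-methylnona-2,4,6-trienoate
Product: 4 (2E,4E,6E)-8-methylnona-2,4,6-trienoic acid
Conditions: LiOH·H2O, THF/MeOH/H2O, 23 °C; then 1 M HCl
Reagents that add atoms: lithium hydroxide [Li+].[OH-]
Why: Saponification (acyl substitution by hydroxide) should cleave the ethyl ester without touching the triene.

Step 3
Reactants: 4 (2E,4E,6E)-8-methylnona-2,4,6-trienoic acid
Product: 5 (2E,4E,6E)-8-methylnona-2,4,6-trienoyl chloride
Conditions: (COCl)2, DMF (cat.), CH2Cl2, 0 to 23 °C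
Reagents that add atoms: oxalyl chloride O=C(Cl)C(=O)Cl
Why: Acyl chloride formation through the chloroiminium (Vilsmeier-type) catalyst should activate the acid under conditions that do not isomerise the triene.

Step 4
Reactants: 6 5-formylfuran-2-carbonitrile
Product: 7 5-[(E)-2-iodoethenyl]furan-2-carbonitrile
Conditions: CrCl2, CHI3, THF, 0 °C
Reagents that add atoms: iodoform IC(I)I
Why: Takai olefination: the geminal dichromium species formed from CHI3 and CrCl2 should add to the aldehyde and eliminate to the (E)-vinyl iodide, the nitrile being inert to divalent chromium.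

Step 5
Reactants: 7 5-[(E)-2-iodoethenyl]furan-2-carbonitrile; 5 (2E,4E,6E)-8-methylnona-2,4,6-trienoyl chloride
Product: 10 (2E,4E,6E)-N-[1-[5-[(E)-2-iodoethenyl]furan-2-yl]ethenyl]-8-methylnona-2,4,6-trienamide, via bromomagnesium ketimide 8 (not isolated), via N-acyl ketimine 9 (not isolated)
Conditions: MeMgBr, THF, 0 to 23 °C; then 5, −20 to 23 °C; Et3N
Reagents that add atoms: methylmagnesium bromide C[Mg]Br
Why: Grignard addition to the nitrile should stop at the magnesium ketimide 8, whose N-acylation by 5 gives the N-acyl ketimine 9 that tautomerises to the conjugated secondary enamide (nitrile-to-enamide sequence), MeMgBr being too slow in halogen–metal exchange to touch the vinyl iodide.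

Step 6
Reactants: 10 (2E,4E,6E)-N-[1-[5-[(E)-2-iodoethenyl]furan-2-yl]ethenyl]-8-methylnona-2,4,6-trienamide
Product: 14 (2E,4E,6E)-N-[(3R)-3-hydroxy-3-[(E)-2-iodoethenyl]-6-oxocyclohexa-1,4-dien-1-yl]-8-methylnona-2,4,6-trienamide, via furan endoperoxide 11 (not isolated), via (Z)-enedione 12 (not isolated), via N-acylimino ketol 13 (not isolated)
Conditions: O2, tetraphenylporphyrin (cat.), visible light, CH2Cl2, −78 °C; Me2S, −78 to −40 °C; cold aqueous wash, MgSO4; then 3,3'-bis(2,4,6-triisopropylphenyl)-1,1'-binaphthalene-2,2'-diyl hydrogen phosphate (10 mol %; the enantiomer that gives 14), 4 Å molecular sieves, CH2Cl2, −40 to 0 °C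
Reagents that add atoms: dioxygen O=O
Why: Proposed new method: singlet oxygen adds across the furan (the most electron-rich diene of 10) to give endoperoxide 11, Me2S reduces it to the (Z)-ene-1,4-dione 12, and the secondary enamide then attacks the C-4 ketone through C-3 in an aza-ene (enamide aldol) step whose N-acyl imine 13 tautomerises to the conjugated 2-amido enone 14; the reasoning is that transfer of the N–H proton to the carbonyl oxygen within a six-membered hydrogen-bonded array, organised by the bifunctional phosphoric acid, raises the nucleophilicity of the cross-conjugated C-3 while the acid activates the ketone. The closest known reaction types are the photooxygenation of furans to (Z)-enediones followed by intramolecular aldol closure to 4-hydroxycyclopentenones, and phosphoric-acid-catalysed aza-ene additions of secondary enamides to activated ketones. The carbocycle is closed at the C-3/C-4 bond in a 6-(enolendo)-exo-trig mode. The C-4 stereocentre, the only one formed, is controlled by the chiral phosphate, which holds the amide N–H and the C-4 carbonyl and so exposes one face of the ketone. The step needs attack by carbon and not by the amide nitrogen (hemiaminal formation is reversible whereas C–C bond formation is not), a Z alkene (fixed by the furan origin and kept by low temperature and exclusion of light after the oxygenation) and oxygenation of the furan in preference to the enamide and the triene (expected from the much higher singlet-oxygen reactivity of a 2,5-disubstituted furan).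

Step 7
Reactants: 14 (2E,4E,6E)-N-[(3R)-3-hydroxy-3-[(E)-2-iodoethenyl]-6-oxocyclohexa-1,4-dien-1-yl]-8-methylnona-2,4,6-trienamide
Product: 15 (2E,4E,6E)-N-[(3R)-3-[(E)-2-iodoethenyl]-6-oxo-3-(triethylsilyloxy)cyclohexa-1,4-dien-1-yl]-8-methylnona-2,4,6-trienamide
Conditions: Et3SiOTf, 2,6-lutidine, CH2Cl2, −78 °C
Reagents that add atoms: triethylsilyl trifluoromethanesulfonate CC[Si](CC)(CC)OS(=O)(=O)C(F)(F)F
Why: O-silylation of the tertiary alcohol by the silyl triflate should mask the hydroxyl so that it can no longer deliver the peroxide to its own face and instead shields that face.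

Step 8
Reactants: 15 (2E,4E,6E)-N-[(3R)-3-[(E)-2-iodoethenyl]-6-oxo-3-(triethylsilyloxy)cyclohexa-1,4-dien-1-yl]-8-methylnona-2,4,6-trienamide
Product: 16 (2E,4E,6E)-N-[(1R,5R,6S)-5-[(E)-2-iodoethenyl]-2-oxo-5-(triethylsilyloxy)-7-oxabicyclo[4.1.0]hept-3-en-3-yl]-8-methylnona-2,4,6-trienamide
Conditions: t-BuOOH (decane solution), DBU, CH2Cl2, 0 °C
Reagents that add atoms: tert-butyl hydroperoxide CC(C)(C)OO
Why: Weitz–Scheffer nucleophilic epoxidation: the tert-butyl peroxide anion should add to C-5 of the unsubstituted enone (the amide-bearing enone is deactivated as a vinylogous imide) anti to the bulky, electronegative silyloxy group on C-4, as it does in 4-silyloxycyclohexenones, and closure of the enolate gives the cis-fused epoxide, which sets C-5 and C-6 relative to C-4.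

Step 9
Reactants: 16 (2E,4E,6E)-N-[(1R,5R,6S)-5-[(E)-2-iodoethenyl]-2-oxo-5-(triethylsilyloxy)-7-oxabicyclo[4.1.0]hept-3-en-3-yl]-8-methylnona-2,4,6-trienamide
Product: 17 (2E,4E,6E)-N-[(1R,5R,6S)-5-hydroxy-5-[(E)-2-iodoethenyl]-2-oxo-7-oxabicyclo[4.1.0]hept-3-en-3-yl]-8-methylnona-2,4,6-trienamide
Conditions: HF·pyridine, pyridine, THF, 0 °C
Reagents that add atoms: none
Why: Fluoride-induced Si–O cleavage under buffered conditions should free the tertiary alcohol without opening the epoxide or touching the vinyl iodide.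

Step 10
Reactants: 18 cyclopentane-1,3-dione
Product: 19 2-(hydroxyimino)cyclopentane-1,3-dione
Conditions: NaNO2, aq. HCl, 0 °C
Reagents that add atoms: sodium nitrite [Na+].[O-]N=O
Why: Nitrosation of the enolised 1,3-dione at C-2 by nitrous acid should give the nitroso compound, which tautomerises to the oxime.

Step 11
Reactants: 19 2-(hydroxyimino)cyclopentane-1,3-dione
Product: 20 2-amino-3-hydroxycyclopent-2-en-1-one hydrochloride
Conditions: H2 (1 atm), Pd/C, HCl, MeOH, 23 °C
Reagents that add atoms: hydrogen chloride Cl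
Why: Catalytic hydrogenation should cleave the N–O bond and reduce the C=N bond, the amine being trapped at once as the hydrochloride of its enolised tautomer, which prevents self-condensation.

Step 12
Reactants: 21 (E)-3-(tributylstannyl)prop-2-en-1-ol
Product: 22 (E)-3-(tributylstannyl)prop-2-enal
Conditions: MnO2, CH2Cl2, 23 °C
Reagents that add atoms: none
Why: Allylic oxidation with MnO2 should stop at the enal and keep both the E geometry and the C–Sn bond.

Step 13
Reactants: 22 (E)-3-(tributylstannyl)prop-2-enal; 23 diethylphosphonoacetic acid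
Product: 24 (2E,4E)-5-(tributylstannyl)penta-2,4-dienoic acid
Conditions: 23, n-BuLi (2 equiv), THF, −78 °C; then 22, −78 to 0 °C; aq. KHSO4 work-up
Reagents that add atoms: none
Why: Horner–Wadsworth–Emmons olefination with the dianion of the phosphonoacetic acid should give the (2E)-acid directly, the dianion being formed before the aldehyde is added so that no butyllithium is left for tin–lithium exchange.

Step 14
Reactants: 24 (2E,4E)-5-(tributylstannyl)penta-2,4-dienoic acid; 20 2-amino-3-hydroxycyclopent-2-en-1-one hydrochloride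
Product: 25 (2E,4E)-N-(2-hydroxy-5-oxocyclopent-1-en-1-yl)-5-(tributylstannyl)penta-2,4-dienamide
Conditions: N-(3-dimethylaminopropyl)-N'-ethylcarbodiimide hydrochloride, HOAt, i-Pr2NEt, DMF, 0 to 23 °C
Reagents that add atoms: none
Why: Carbodiimide/HOAt amide coupling should acylate the weakly nucleophilic amine on nitrogen (any enol ester formed first should rearrange to the more stable amide) without the strong acid that would cleave the vinylstannane.

Step 15
Reactants: 17 (2E,4E,6E)-N-[(1R,5R,6S)-5-hydroxy-5-[(E)-2-iodoethenyl]-2-oxo-7-oxabicyclo[4.1.0]hept-3-en-3-yl]-8-methylnona-2,4,6-trienamide; 25 (2E,4E)-N-(2-hydroxy-5-oxocyclopent-1-en-1-yl)-5-(tributylstannyl)penta-2,4-dienamide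
Product: 26 (2E,4E,6E)-N-[(1R,5S,6S)-5-hydroxy-5-[(1E,3E,5E)-7-[(2-hydroxy-5-oxocyclopent-1-en-1-yl)amino]-7-oxohepta-1,3,5-trien-1-yl]-2-oxo-7-oxabicyclo[4.1.0]hept-3-en-3-yl]-8-methylnona-2,4,6-trienamide (CNP0215439.3)
Conditions: Pd2(dba)3, AsPh3, DMF, 23 °C, dark
Reagents that add atoms: none
Why: Stille cross-coupling with zerovalent palladium (AsPh3 speeds up transmetalation) should join the two sp2 carbons with retention of both E geometries under neutral conditions at room temperature, which the epoxy ketone, the free tertiary alcohol and the acidic enol should tolerate.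

**Compound list**

1 | (E)-4-methylpent-2-enal | CC(C)/C=C/C=O | starting material
2 | triethyl (E)-4-phosphonocrotonate | CCOC(=O)/C=C/CP(=O)(OCC)OCC | starting material
3 | ethyl (2E,4E,6E)-8-methylnona-2,4,6-trienoate | CC(C)/C=C/C=C/C=C/C(=O)OCC | intermediate
4 | (2E,4E,6E)-8-methylnona-2,4,6-trienoic acid | CC(C)/C=C/C=C/C=C/C(=O)O | intermediate
5 | (2E,4E,6E)-8-methylnona-2,4,6-trienoyl chloride | CC(C)/C=C/C=C/C=C/C(=O)Cl | intermediate
6 | 5-formylfuran-2-carbonitrile | O=Cc1ccc(C#N)o1 | starting material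
7 | 5-[(E)-2-iodoethenyl]furan-2-carbonitrile | N#Cc1ccc(/C=C/I)o1 | intermediate
8 | bromomagnesium 1-[5-[(E)-2-iodoethenyl]furan-2-yl]ethan-1-iminide | CC(=N[Mg]Br)c1ccc(/C=C/I)o1 | intermediate
9 | (2E,4E,6E)-N-[1-[5-[(E)-2-iodoethenyl]furan-2-yl]ethylidene]-8-methylnona-2,4,6-trienamide | CC(=NC(=O)/C=C/C=C/C=C/C(C)C)c1ccc(/C=C/I)o1 | intermediate
10 | (2E,4E,6E)-N-[1-[5-[(E)-2-iodoethenyl]furan-2-yl]ethenyl]-8-methylnona-2,4,6-trienamide | C=C(NC(=O)/C=C/C=C/C=C/C(C)C)c1ccc(/C=C/I)o1 | intermediate
11 | (2E,4E,6E)-N-[1-[4-[(E)-2-iodoethenyl]-2,3,7-trioxabicyclo[2.2.1]hept-5-en-1-yl]ethenyl]-8-methylnona-2,4,6-trienamide (racemic) | C=C(NC(=O)/C=C/C=C/C=C/C(C)C)C12C=CC(/C=C/I)(OO1)O2 | intermediate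
12 | (2E,4E,6E)-N-[(4Z,7E)-8-iodo-3,6-dioxoocta-1,4,7-trien-2-yl]-8-methylnona-2,4,6-trienamide | C=C(NC(=O)/C=C/C=C/C=C/C(C)C)C(=O)/C=C\C(=O)/C=C/I | intermediate
13 | (2E,4E,6E)-N-[(3S)-3-hydroxy-3-[(E)-2-iodoethenyl]-6-oxocyclohex-4-en-1-ylidene]-8-methylnona-2,4,6-trienamide | CC(C)/C=C/C=C/C=C/C(=O)N=C1C[C@@](O)(/C=C/I)C=CC1=O | intermediate
14 | (2E,4E,6E)-N-[(3R)-3-hydroxy-3-[(E)-2-iodoethenyl]-6-oxocyclohexa-1,4-dien-1-yl]-8-methylnona-2,4,6-trienamide | CC(C)/C=C/C=C/C=C/C(=O)NC1=C[C@@](O)(/C=C/I)C=CC1=O | intermediate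
15 | (2E,4E,6E)-N-[(3R)-3-[(E)-2-iodoethenyl]-6-oxo-3-(triethylsilyloxy)cyclohexa-1,4-dien-1-yl]-8-methylnona-2,4,6-trienamide | CC(C)/C=C/C=C/C=C/C(=O)NC1=C[C@@](O[Si](CC)(CC)CC)(/C=C/I)C=CC1=O | intermediate
16 | (2E,4E,6E)-N-[(1R,5R,6S)-5-[(E)-2-iodoethenyl]-2-oxo-5-(triethylsilyloxy)-7-oxabicyclo[4.1.0]hept-3-en-3-yl]-8-methylnona-2,4,6-trienamide | CC(C)/C=C/C=C/C=C/C(=O)NC1=C[C@@](O[Si](CC)(CC)CC)(/C=C/I)[C@H]2O[C@H]2C1=O | intermediate
17 | (2E,4E,6E)-N-[(1R,5R,6S)-5-hydroxy-5-[(E)-2-iodoethenyl]-2-oxo-7-oxabicyclo[4.1.0]hept-3-en-3-yl]-8-methylnona-2,4,6-trienamide | CC(C)/C=C/C=C/C=C/C(=O)NC1=C[C@@](O)(/C=C/I)[C@H]2O[C@H]2C1=O | intermediate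
18 | cyclopentane-1,3-dione | O=C1CCC(=O)C1 | starting material
19 | 2-(hydroxyimino)cyclopentane-1,3-dione | ON=C1C(=O)CCC1=O | intermediate
20 | 2-amino-3-hydroxycyclopent-2-en-1-one hydrochloride | NC1=C(O)CCC1=O.Cl | intermediate
21 | (E)-3-(tributylstannyl)prop-2-en-1-ol | CCCC[Sn](CCCC)(CCCC)/C=C/CO | starting material
22 | (E)-3-(tributylstannyl)prop-2-enal | CCCC[Sn](CCCC)(CCCC)/C=C/C=O | intermediate
23 | diethylphosphonoacetic acid | CCOP(=O)(CC(=O)O)OCC | starting material
24 | (2E,4E)-5-(tributylstannyl)penta-2,4-dienoic acid | CCCC[Sn](CCCC)(CCCC)/C=C/C=C/C(=O)O | intermediate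
25 | (2E,4E)-N-(2-hydroxy-5-oxocyclopent-1-en-1-yl)-5-(tributylstannyl)penta-2,4-dienamide | CCCC[Sn](CCCC)(CCCC)/C=C/C=C/C(=O)NC1=C(O)CCC1=O | intermediate
26 | (2E,4E,6E)-N-[(1R,5S,6S)-5-hydroxy-5-[(1E,3E,5E)-7-[(2-hydroxy-5-oxocyclopent-1-en-1-yl)amino]-7-oxohepta-1,3,5-trien-1-yl]-2-oxo-7-oxabicyclo[4.1.0]hept-3-en-3-yl]-8-methylnona-2,4,6-trienamide | CC(C)/C=C/C=C/C=C/C(=O)NC1=C[C@@](O)(/C=C/C=C/C=C/C(=O)NC2=C(O)CCC2=O)[C@H]2O[C@H]2C1=O | target

**Step count.** Total: 15 steps. Longest linear sequence: 9 steps (steps 1, 2, 3, 5, 6, 7, 8, 9 and 15).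

**Steps most likely to fail**

Step 6 (Proposed new method). What may go wrong:
- attack of the amide nitrogen instead of C-3 on the C-4 ketone, followed by dehydration towards a pyridinol;
- Z-to-E isomerisation of the enedione before ring closure;
- oxygenation of the enamide or triene instead of the furan;
- low enantioselectivity through an uncatalysed background cyclisation.

Fallback by known chemistry, setting out from 5 and returning at 14: acylation of 2,5-dimethoxyaniline with 5 (pyridine, CH2Cl2) should give (2E,4E,6E)-N-(2,5-dimethoxyphenyl)-8-methylnona-2,4,6-trienamide F1. Oxidative dearomatisation with PhI(OAc)2 in MeOH at 0 °C should give the quinone monoketal (2E,4E,6E)-N-(6,6-dimethoxy-3-oxocyclohexa-1,4-dien-1-yl)-8-methylnona-2,4,6-trienamide F2. 1,2-Addition of (E)-2-(tributylstannyl)ethenyllithium (from (E)-1,2-bis(tributylstannyl)ethene and n-BuLi, THF, −78 °C, in excess) to the free ketone should give racemic (2E,4E,6E)-N-[3-hydroxy-6,6-dimethoxy-3-[(E)-2-(tributylstannyl)ethenyl]cyclohexa-1,4-dien-1-yl]-8-methylnona-2,4,6-trienamide F3. I2 (CH2Cl2, 0 °C) should exchange tin for iodine with retention to give racemic (2E,4E,6E)-N-[3-hydroxy-3-[(E)-2-iodoethenyl]-6,6-dimethoxycyclohexa-1,4-dien-1-yl]-8-methylnona-2,4,6-trienamide F4. Aqueous oxalic acid in THF should cleave the ketal to racemic (2E,4E,6E)-N-[3-hydroxy-3-[(E)-2-iodoethenyl]-6-oxocyclohexa-1,4-dien-1-yl]-8-methylnona-2,4,6-trienamide F5. Preparative chromatography on a chiral stationary phase should then separate 14 from (2E,4E,6E)-N-[(3S)-3-hydroxy-3-[(E)-2-iodoethenyl]-6-oxocyclohexa-1,4-dien-1-yl]-8-methylnona-2,4,6-trienamide F6.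

Step 8. What may go wrong: poor facial selectivity in the peroxide addition (attack syn to the silyloxy group), or competing epoxidation of the amide-bearing enone. Fallback, setting out from 15 and returning at 16: the choice of face is handed from the substrate to a catalyst. A phase-transfer Weitz–Scheffer epoxidation with NaOCl and N-(9-anthracenylmethyl)cinchonidinium bromide, or its cinchoninium pseudo-enantiomer (toluene, −20 °C), would be used. The matched ammonium salt is the one whose ion pair delivers the oxidant to the face anti to the silyloxy group. No new compound is made, F0.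

Step 15. What may go wrong: slow transmetalation with competing protodestannylation of 25 by its own acidic enol, homocoupling of the stannane, or E/Z scrambling of the polyene. Fallback, setting out from 17 and 20 and returning at 26: a tin-free Heck coupling. (2E)-Penta-2,4-dienoic acid would be coupled with 20 (carbodiimide, HOAt, i-Pr2NEt, DMF) to give (2E)-N-(2-hydroxy-5-oxocyclopent-1-en-1-yl)penta-2,4-dienamide F7. Pd(OAc)2 and Ag2CO3 in DMF at 23 °C should then couple 17 at the terminal CH2 of F7, and β-hydride elimination should give the (E,E,E)-triene of 26.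

Further compounds
F1 | step 6 | (2E,4E,6E)-N-(2,5-dimethoxyphenyl)-8-methylnona-2,4,6-trienamide | COc1ccc(OC)c(NC(=O)/C=C/C=C/C=C/C(C)C)c1
F2 | step 6 | (2E,4E,6E)-N-(6,6-dimethoxy-3-oxocyclohexa-1,4-dien-1-yl)-8-methylnona-2,4,6-trienamide | COC1(OC)C=CC(=O)C=C1NC(=O)/C=C/C=C/C=C/C(C)C
F3 | step 6 | (2E,4E,6E)-N-[3-hydroxy-6,6-dimethoxy-3-[(E)-2-(tributylstannyl)ethenyl]cyclohexa-1,4-dien-1-yl]-8-methylnona-2,4,6-trienamide (racemic) | CCCC[Sn](CCCC)(CCCC)/C=C/C1(O)C=CC(OC)(OC)C(NC(=O)/C=C/C=C/C=C/C(C)C)=C1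
F4 | step 6 | (2E,4E,6E)-N-[3-hydroxy-3-[(E)-2-iodoethenyl]-6,6-dimethoxycyclohexa-1,4-dien-1-yl]-8-methylnona-2,4,6-trienamide (racemic) | I/C=C/C1(O)C=CC(OC)(OC)C(NC(=O)/C=C/C=C/C=C/C(C)C)=C1
F5 | step 6 | (2E,4E,6E)-N-[3-hydroxy-3-[(E)-2-iodoethenyl]-6-oxocyclohexa-1,4-dien-1-yl]-8-methylnona-2,4,6-trienamide (racemic) | CC(C)/C=C/C=C/C=C/C(=O)NC1=CC(O)(/C=C/I)C=CC1=O
F6 | step 6 | (2E,4E,6E)-N-[(3S)-3-hydroxy-3-[(E)-2-iodoethenyl]-6-oxocyclohexa-1,4-dien-1-yl]-8-methylnona-2,4,6-trienamide | CC(C)/C=C/C=C/C=C/C(=O)NC1=C[C@](O)(/C=C/I)C=CC1=O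
F0 | step 8 | none | none
F7 | step 15 | (2E)-N-(2-hydroxy-5-oxocyclopent-1-en-1-yl)penta-2,4-dienamide | C=C/C=C/C(=O)NC1=C(O)CCC1=O
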